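**Retrosynthetic overview**
- Gericudranin E is reached by hydrogenolysis of its 5,7,4''-tri-O-benzyl ether. Rings A and B and the pendant benzyl ring arrive intact; ring C is the only ring made, and it is made last.
- Ring C is opened at O1–C2. C2 is a benzylic ether carbon para to the ring B hydroxyl, so two-electron oxidation of the open-chain 4-alkylphenol makes C2 the exocyclic carbon of a para-quinone methide, which the C8a hydroxyl can capture.
- The open-chain ketol (C4 ketone, C3 carbinol) is cut at C4–C4a into a ring A aryllithium and a Weinreb amide whose C3 centre comes, already R, from D-tyrosine.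
- The ring A bromide comes from 2,4,6-trihydroxybenzaldehyde. Its formyl carbon becomes the C6 benzylic CH2 (Grignard addition, ionic hydrogenation); its 4-hydroxyl, para to that carbon, is kept apart as a MOM ether and becomes O1.

Key step: step 11

Remark: atoms are numbered as in the flavanonol (ring A = C4a–C8a, ring B = the aryl group on C2, ring C = the pyranone); the 4-hydroxybenzyl ring on C6 is called the pendant ring.

Step 1
Reactants: 1 2,4,6-trihydroxybenzaldehyde
Product: 2 2,6-dihydroxy-4-(methoxymethoxy)benzaldehyde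
Conditions: MOMCl (1.0 equiv), i-Pr2NEt, THF/CH2Cl2, 0 °C
Reagents that add atoms: chloromethyl methyl ether, COCCl
Why: The 4-hydroxyl is the least hindered and most acidic phenol (para to the formyl group and not flanking it), so one equivalent of MOMCl with a hindered amine should cap it first in a Williamson-type O-alkylation (MOM acetal formation), any bis-ether being removed by chromatography.

Step 2
Reactants: 2 2,6-dihydroxy-4-(methoxymethoxy)benzaldehyde
Product: 3 2,6-bis(benzyloxy)-4-(methoxymethoxy)benzaldehyde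
Conditions: BnBr, K2CO3, DMF, 60 °C
Reagents that add atoms: benzyl bromide, BrCc1ccccc1
Why: Williamson etherification of both remaining ortho phenols under carbonate/DMF conditions, to which the aldehyde and the MOM acetal are inert.

Step 3
Reactants: 3 2,6-bis(benzyloxy)-4-(methoxymethoxy)benzaldehyde; 4 1-(benzyloxy)-4-bromobenzene
Product: 6 [2,6-bis(benzyloxy)-4-(methoxymethoxy)phenyl][4-(benzyloxy)phenyl]methanol (racemic), via arylmagnesium bromide 5 (not isolated)
Conditions: 4, Mg, I2 (cat.), THF, reflux; then 3, THF, 0 °C to rt; aq. NH4Cl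
Reagents that add atoms: none
Why: Grignard addition of the arylmagnesium bromide to the aldehyde carbonyl, which the two ortho benzyloxy groups can chelate to magnesium rather than block; the carbinol centre formed is racemic and is removed in step 4.

Step 4
Reactants: 6 [2,6-bis(benzyloxy)-4-(methoxymethoxy)phenyl][4-(benzyloxy)phenyl]methanol
Product: 7 1,3-bis(benzyloxy)-2-[4-(benzyloxy)benzyl]-5-(methoxymethoxy)benzene
Conditions: Et3SiH, CF3CO2H, CH2Cl2, −40 to 0 °C
Reagents that add atoms: none
Why: Ionic hydrogenation: the diarylmethyl cation, stabilised by four alkoxy groups, forms with little acid at low temperature and is reduced by hydride transfer from Et3SiH before the aryl MOM acetal is attacked.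

Step 5
Reactants: 7 1,3-bis(benzyloxy)-2-[4-(benzyloxy)benzyl]-5-(methoxymethoxy)benzene
Product: 8 1,3-bis(benzyloxy)-2-[4-(benzyloxy)benzyl]-4-bromo-5-(methoxymethoxy)benzene
Conditions: NBS (1.0 equiv), MeCN, 0 °C, dark
Reagents that add atoms: N-bromosuccinimide, O=C1CCC(=O)N1Br
Why: Electrophilic aromatic bromination goes to one of the two equivalent ring A positions flanked by OMOM and OBn (activated by three oxygens), far ahead of the mono-oxygenated pendant ring, and the first bromine slows a second substitution.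

Step 6
Reactants: 9 D-tyrosine
Product: 10 (R)-2-hydroxy-3-(4-hydroxyphenyl)propanoic acid
Conditions: NaNO2, 1 M H2SO4, 0 °C to rt
Reagents that add atoms: water, O
Why: Diazotisation of the α-amino acid and hydrolysis with net retention (double inversion through the α-lactone) is the standard route from amino acids to α-hydroxy acids, so the R centre of D-tyrosine becomes the R carbinol that ends as C3.

Step 7
Reactants: 10 (R)-2-hydroxy-3-(4-hydroxyphenyl)propanoic acid
Product: 11 (R)-2-hydroxy-3-(4-hydroxyphenyl)-N-methoxy-N-methylpropanamide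
Conditions: MeNHOMe·HCl, EDC·HCl, HOBt, N-methylmorpholine, DMF, 0 °C to rt
Reagents that add atoms: N,O-dimethylhydroxylamine hydrochloride, CNOC.Cl
Why: Carbodiimide/HOBt amide coupling gives the Weinreb amide because the amine outcompetes the free hydroxyls for the active ester, and an α-hydroxy acid has no oxazolone pathway for racemisation.

Step 8
Reactants: 11 (R)-2-hydroxy-3-(4-hydroxyphenyl)-N-methoxy-N-methylpropanamide
Product: 12 (R)-2-(tert-butyldimethylsilyloxy)-3-[4-(tert-butyldimethylsilyloxy)phenyl]-N-methoxy-N-methylpropanamide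
Conditions: TBSCl, imidazole, DMF, rt
Reagents that add atoms: tert-butyldimethylsilyl chloride, CC(C)(C)[Si](C)(C)Cl
Why: Silyl ether formation on both the phenol and the secondary alcohol removes the acidic protons before the organolithium step and leaves the stereocentre untouched.

Step 9
Reactants: 8 1,3-bis(benzyloxy)-2-[4-(benzyloxy)benzyl]-4-bromo-5-(methoxymethoxy)benzene; 12 (R)-2-(tert-butyldimethylsilyloxy)-3-[4-(tert-butyldimethylsilyloxy)phenyl]-N-methoxy-N-methylpropanamide
Product: 14 (R)-1-[4,6-bis(benzyloxy)-5-(4-benzyloxybenzyl)-2-(methoxymethoxy)phenyl]-2-(tert-butyldimethylsilyloxy)-3-[4-(tert-butyldimethylsilyloxy)phenyl]propan-1-one, via aryllithium 13 (not isolated)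
Conditions: 8, n-BuLi, THF, −78 °C; then 12, −78 to −30 °C; aq. NH4Cl
Reagents that add atoms: none
Why: Bromine–lithium exchange at −78 °C outruns deprotonation of benzylic positions, and the aryllithium adds once to the amide to give a chelated tetrahedral adduct that collapses only on work-up (Weinreb ketone synthesis), so neither over-addition nor enolisation of the α-silyloxy centre is expected.

Step 10
Reactants: 14 (R)-1-[4,6-bis(benzyloxy)-5-(4-benzyloxybenzyl)-2-(methoxymethoxy)phenyl]-2-(tert-butyldimethylsilyloxy)-3-[4-(tert-butyldimethylsilyloxy)phenyl]propan-1-one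
Product: 15 (R)-1-[4,6-bis(benzyloxy)-5-(4-benzyloxybenzyl)-2-hydroxyphenyl]-2-hydroxy-3-(4-hydroxyphenyl)propan-1-one
Conditions: HCl (ca. 2 M), MeOH/THF, 40 °C
Reagents that add atoms: none
Why: Acid-catalysed methanolysis cleaves the chelation-activated aryl MOM acetal, the secondary silyl ether and, more slowly, the phenolic silyl ether in one operation, while benzyl ethers are stable and the mild acidity should not enolise the hindered α-ketol.

Step 11
Reactants: 15 (R)-1-[4,6-bis(benzyloxy)-5-(4-benzyloxybenzyl)-2-hydroxyphenyl]-2-hydroxy-3-(4-hydroxyphenyl)propan-1-one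
Product: 17 (2R,3R)-5,7-bis(benzyloxy)-6-(4-benzyloxybenzyl)-3-hydroxy-2-(4-hydroxyphenyl)chroman-4-one, via para-quinone methide 16 (not isolated)
Conditions: reticulated vitreous carbon anode, Pt cathode, undivided cell, constant potential at the first anodic wave (ca. +1.1 V vs Ag/AgCl, fixed by cyclic voltammetry), n-Bu4NBF4 (0.1 M), 2,6-lutidine (2 equiv), MeCN/(CF3)2CHOH 4:1, 5 mM, 0 °C, stopped at about 2 F/mol
Reagents that add atoms: none
Why: Proposed new method: ring B carries the only phenol of 15 that is free to hydrogen-bond to 2,6-lutidine (the ring A hydroxyl is locked in a chelate with the ketone), so it should be oxidised first, in a two-electron, two-proton sequence (phenoxyl radical, phenoxonium ion, loss of the benzylic proton) to para-quinone methide 16, whose exocyclic carbon is then attacked by the C8a hydroxyl in an intramolecular oxa-Michael addition that forms O1–C2 and rearomatises ring B. The closest known reactions are the anodic side-chain functionalisation of 4-alkylphenols through quinone methides and the oxidant-mediated cyclisation of 2'-hydroxydihydrochalcones to flavanones; the anodic closure of an α-ketol of this kind is new. Ring C closes in a 6-exo-trig mode, since the C2=C1' bond that is attacked lies outside the ring being formed. C3 is carried unchanged from D-tyrosine and controls C2: in the half-chair transition state the C3 hydroxyl and the quinone methide ring both sit pseudo-equatorial, which leads to the 2,3-trans (2R,3R) isomer, also the more stable one. The step needs oxidation of ring B in preference to ring A, the pendant benzyloxybenzyl ring and the product phenol, which the chelation of the ring A hydroxyl, the controlled potential and the charge limit are meant to secure, and it needs ring closure to outrun the base-mediated shift of the C3 hydrogen in 16, which the weak hindered base, the fluorinated co-solvent, the low temperature and the high dilution should favour.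

Step 12
Reactants: 17 (2R,3R)-5,7-bis(benzyloxy)-6-(4-benzyloxybenzyl)-3-hydroxy-2-(4-hydroxyphenyl)chroman-4-one
Product: 18 gericudranin E, (2R,3R)-3,5,7-trihydroxy-6-(4-hydroxybenzyl)-2-(4-hydroxyphenyl)chroman-4-one
Conditions: H2 (1 atm), Pd/C (10%), EtOAc/MeOH, rt
Reagents that add atoms: none
Why: Catalytic hydrogenolysis of the three benzyl aryl ethers under mild neutral conditions, which are standard for benzylated dihydroflavonols and leave the C4 ketone, the diarylmethane and the C2–O1 bond, and thus both stereocentres, intact.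

**Compound list**
1 | 2,4,6-trihydroxybenzaldehyde | O=Cc1c(O)cc(O)cc1O | starting material
2 | 2,6-dihydroxy-4-(methoxymethoxy)benzaldehyde | COCOc1cc(O)c(C=O)c(O)c1 | intermediate
3 | 2,6-bis(benzyloxy)-4-(methoxymethoxy)benzaldehyde | COCOc1cc(OCc2ccccc2)c(C=O)c(OCc2ccccc2)c1 | intermediate
4 | 1-(benzyloxy)-4-bromobenzene | Brc1ccc(OCc2ccccc2)cc1 | starting material
5 | [4-(benzyloxy)phenyl]magnesium bromide (formed in the flask) | Br[Mg]c1ccc(OCc2ccccc2)cc1 | intermediate
6 | [2,6-bis(benzyloxy)-4-(methoxymethoxy)phenyl][4-(benzyloxy)phenyl]methanol (racemic) | COCOc1cc(OCc2ccccc2)c(C(O)c2ccc(OCc3ccccc3)cc2)c(OCc2ccccc2)c1 | intermediate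
7 | 1,3-bis(benzyloxy)-2-[4-(benzyloxy)benzyl]-5-(methoxymethoxy)benzene | COCOc1cc(OCc2ccccc2)c(Cc2ccc(OCc3ccccc3)cc2)c(OCc2ccccc2)c1 | intermediate
8 | 1,3-bis(benzyloxy)-2-[4-(benzyloxy)benzyl]-4-bromo-5-(methoxymethoxy)benzene | COCOc1cc(OCc2ccccc2)c(Cc2ccc(OCc3ccccc3)cc2)c(OCc2ccccc2)c1Br | intermediate
9 | D-tyrosine | N[C@H](Cc1ccc(O)cc1)C(=O)O | starting material
10 | (R)-2-hydroxy-3-(4-hydroxyphenyl)propanoic acid | O=C(O)[C@H](O)Cc1ccc(O)cc1 | intermediate
11 | (R)-2-hydroxy-3-(4-hydroxyphenyl)-N-methoxy-N-methylpropanamide | CON(C)C(=O)[C@H](O)Cc1ccc(O)cc1 | intermediate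
12 | (R)-2-(tert-butyldimethylsilyloxy)-3-[4-(tert-butyldimethylsilyloxy)phenyl]-N-methoxy-N-methylpropanamide | CON(C)C(=O)[C@H](O[Si](C)(C)C(C)(C)C)Cc1ccc(O[Si](C)(C)C(C)(C)C)cc1 | intermediate
13 | [2,4-bis(benzyloxy)-3-(4-benzyloxybenzyl)-6-(methoxymethoxy)phenyl]lithium (formed in the flask) | COCOc1cc(OCc2ccccc2)c(Cc2ccc(OCc3ccccc3)cc2)c(OCc2ccccc2)c1[Li] | intermediate
14 | (R)-1-[4,6-bis(benzyloxy)-5-(4-benzyloxybenzyl)-2-(methoxymethoxy)phenyl]-2-(tert-butyldimethylsilyloxy)-3-[4-(tert-butyldimethylsilyloxy)phenyl]propan-1-one | O=C([C@H](O[Si](C)(C)C(C)(C)C)Cc1ccc(O[Si](C)(C)C(C)(C)C)cc1)c1c(OCOC)cc(OCc2ccccc2)c(Cc2ccc(OCc3ccccc3)cc2)c1OCc1ccccc1 | intermediate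
15 | (R)-1-[4,6-bis(benzyloxy)-5-(4-benzyloxybenzyl)-2-hydroxyphenyl]-2-hydroxy-3-(4-hydroxyphenyl)propan-1-one | O=C([C@H](O)Cc1ccc(O)cc1)c1c(O)cc(OCc2ccccc2)c(Cc2ccc(OCc3ccccc3)cc2)c1OCc1ccccc1 | intermediate
16 | (R)-4-{3-[4,6-bis(benzyloxy)-5-(4-benzyloxybenzyl)-2-hydroxyphenyl]-2-hydroxy-3-oxopropylidene}cyclohexa-2,5-dien-1-one (para-quinone methide, formed in the flask) | O=C([C@H](O)C=C1C=CC(=O)C=C1)c1c(O)cc(OCc2ccccc2)c(Cc2ccc(OCc3ccccc3)cc2)c1OCc1ccccc1 | intermediate
17 | (2R,3R)-5,7-bis(benzyloxy)-6-(4-benzyloxybenzyl)-3-hydroxy-2-(4-hydroxyphenyl)chroman-4-one | O=C1c2c(cc(OCc3ccccc3)c(Cc3ccc(OCc4ccccc4)cc3)c2OCc2ccccc2)O[C@H](c2ccc(O)cc2)[C@H]1O | intermediate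
18 | gericudranin E, (2R,3R)-3,5,7-trihydroxy-6-(4-hydroxybenzyl)-2-(4-hydroxyphenyl)chroman-4-one | O=C1c2c(cc(O)c(Cc3ccc(O)cc3)c2O)O[C@H](c2ccc(O)cc2)[C@H]1O | target

Total step count: 12
Longest linear sequence: 9 steps (steps 1–5, then 9–12)

**Steps most likely to fail**

1. Step 11 (anodic cyclisation). Three processes could defeat it: the phenoxyl radicals may couple before the second electron transfer; the C3 hydrogen of the quinone methide may shift to give the achiral diketone tautomer, with loss of the C3 centre; and the product phenol may be oxidised on to the flavonol. The fallback closes ring C by epoxide opening instead of oxidation; it sets out from bromide 8 and comes back at target 18. Bromine–lithium exchange of 8 (n-BuLi, THF, −78 °C) and acylation with N-methoxy-N-methylacetamide would give 1-[4,6-bis(benzyloxy)-5-(4-benzyloxybenzyl)-2-(methoxymethoxy)phenyl]ethan-1-one F1. Claisen–Schmidt condensation with 4-(benzyloxy)benzaldehyde (KOH, EtOH/THF) would give the (E)-chalcone F2. Juliá–Colonna epoxidation (poly-L-leucine, urea–H2O2, DBU, THF) would give the (2R,3S)-epoxy ketone F3, which fixes the future C3. Methanolic HCl would then remove the MOM group and let the freed phenol open the epoxide at its benzylic carbon to (2R,3R)-5,7-bis(benzyloxy)-6-(4-benzyloxybenzyl)-2-[4-(benzyloxy)phenyl]-3-hydroxychroman-4-one F4. Hydrogenolysis under the conditions of step 12 would deliver 18.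

2. Step 9 (aryllithium plus Weinreb amide). The doubly ortho-substituted aryllithium may act as a base towards the hindered amide or a benzylic CH2 instead of adding to the carbonyl, returning debrominated arene. The fallback uses a more electrophilic carbonyl and restores the oxidation level afterwards; it sets out from amide 12 and bromide 8 and comes back at ketone 14. Reduction of 12 with i-Bu2AlH (THF, −78 °C) would give (R)-2-(tert-butyldimethylsilyloxy)-3-[4-(tert-butyldimethylsilyloxy)phenyl]propanal F5. Addition of aryllithium 13, if needed after transmetalation with CeCl3, would give the secondary alcohol (2R)-1-[4,6-bis(benzyloxy)-5-(4-benzyloxybenzyl)-2-(methoxymethoxy)phenyl]-2-(tert-butyldimethylsilyloxy)-3-[4-(tert-butyldimethylsilyloxy)phenyl]propan-1-ol F6 as a mixture of carbinol epimers. Dess–Martin oxidation would converge both epimers on 14.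

3. Step 1 (mono-protection of the triol). Over-alkylation is the risk: once the 4-hydroxyl is capped, the ortho hydroxyl that is not engaged in the chelate can compete, giving mixtures of mono- and bis-ethers. The fallback separates the positions by steric bulk instead of acidity; it sets out from 1 and comes back at aldehyde 3. TIPSCl (1 equiv, imidazole, DMF, 0 °C) should silylate only the unhindered 4-hydroxyl to give 2,6-dihydroxy-4-(triisopropylsilyloxy)benzaldehyde F7. Mitsunobu benzylation (BnOH, PPh3, DIAD, THF) would give 2,6-bis(benzyloxy)-4-(triisopropylsilyloxy)benzaldehyde F8. Buffered n-Bu4NF/AcOH would give 2,6-bis(benzyloxy)-4-hydroxybenzaldehyde F9, and MOMCl/i-Pr2NEt would then give 3.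

**Further compounds**
F1 | step 11 | 1-[4,6-bis(benzyloxy)-5-(4-benzyloxybenzyl)-2-(methoxymethoxy)phenyl]ethan-1-one | CC(=O)c1c(OCOC)cc(OCc2ccccc2)c(Cc2ccc(OCc3ccccc3)cc2)c1OCc1ccccc1
F2 | step 11 | (E)-1-[4,6-bis(benzyloxy)-5-(4-benzyloxybenzyl)-2-(methoxymethoxy)phenyl]-3-[4-(benzyloxy)phenyl]prop-2-en-1-one | O=C(/C=C/c1ccc(OCc2ccccc2)cc1)c1c(OCOC)cc(OCc2ccccc2)c(Cc2ccc(OCc3ccccc3)cc2)c1OCc1ccccc1
F3 | step 11 | [4,6-bis(benzyloxy)-5-(4-benzyloxybenzyl)-2-(methoxymethoxy)phenyl]{(2R,3S)-3-[4-(benzyloxy)phenyl]oxiran-2-yl}methanone | O=C([C@@H]1O[C@H]1c1ccc(OCc2ccccc2)cc1)c1c(OCOC)cc(OCc2ccccc2)c(Cc2ccc(OCc3ccccc3)cc2)c1OCc1ccccc1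
F4 | step 11 | (2R,3R)-5,7-bis(benzyloxy)-6-(4-benzyloxybenzyl)-2-[4-(benzyloxy)phenyl]-3-hydroxychroman-4-one | O=C1c2c(cc(OCc3ccccc3)c(Cc3ccc(OCc4ccccc4)cc3)c2OCc2ccccc2)O[C@H](c2ccc(OCc3ccccc3)cc2)[C@H]1O
F5 | step 9 | (R)-2-(tert-butyldimethylsilyloxy)-3-[4-(tert-butyldimethylsilyloxy)phenyl]propanal | O=C[C@H](O[Si](C)(C)C(C)(C)C)Cc1ccc(O[Si](C)(C)C(C)(C)C)cc1
F6 | step 9 | (2R)-1-[4,6-bis(benzyloxy)-5-(4-benzyloxybenzyl)-2-(methoxymethoxy)phenyl]-2-(tert-butyldimethylsilyloxy)-3-[4-(tert-butyldimethylsilyloxy)phenyl]propan-1-ol (both C1 epimers) | OC([C@H](O[Si](C)(C)C(C)(C)C)Cc1ccc(O[Si](C)(C)C(C)(C)C)cc1)c1c(OCOC)cc(OCc2ccccc2)c(Cc2ccc(OCc3ccccc3)cc2)c1OCc1ccccc1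
F7 | step 1 | 2,6-dihydroxy-4-(triisopropylsilyloxy)benzaldehyde | CC(C)[Si](Oc1cc(O)c(C=O)c(O)c1)(C(C)C)C(C)C
F8 | step 1 | 2,6-bis(benzyloxy)-4-(triisopropylsilyloxy)benzaldehyde | CC(C)[Si](Oc1cc(OCc2ccccc2)c(C=O)c(OCc2ccccc2)c1)(C(C)C)C(C)C
F9 | step 1 | 2,6-bis(benzyloxy)-4-hydroxybenzaldehyde | O=Cc1c(OCc2ccccc2)cc(O)cc1OCc1ccccc1
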